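Take each earlier run once it has gone flat and ask what fraction of the L charged stands as G, while J is fed in and Q is held.

the same everywhere: L 15 mM; Q 5.2 mM (held)
- ash: J 7.5 mM (fed, over 1.0 min); run made earlier
- elm: J 30 mM (fed, over 1.0 min); run made earlier
- flask: J 15.0 mM (fed, over 1.0 min); time 8.0 min

| run | time / min | G / % | L / % |
|---|---|---|---|
| ash | 0.667 | 43.8 | 57.9 |
| ash | 1.33 | 56.9 | 43.1 |
| ash | 2.00 | 61.3 | 37.3 |
| ash | 3.00 | 63.8 | 35.9 |
| ash | 4.00 | 62.2 | 35.4 |
| ash | 5.00 | 64.8 | 36.9 |
| elm | 0.250 | 18.0 | 80.8 |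
| elm | 0.667 | 38.0 | 61.5 |
| elm | 1.33 | 48.5 | 48.8 |
| elm | 2.00 | 57.3 | 43.9 |
| elm | 3.00 | 63.3 | 35.5 |
| elm | 4.00 | 63.6 | 37.3 |
| elm | 5.00 | 62.3 | 34.8 |

(standard deviation of a reading: 1 percentage point)

- at the start none of Q is in solution

* concentration of G at 8.0 min, in mM
* concentration of L at 8.0 min, in mM
* concentration of E at 8.0 min, in mM

Call this number the plateau fraction f, meaning G over G plus L, pooled over the readings from 3.00 min on. Pooling both runs gives 63.8 %.

| Run | J per L charged | f, as read |
|---|---|---|
| ash | 0.500 | 63.8 % |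
| elm | 2.00 | 63.7 % |

The two values differ by 0.100 percentage points, while a reading scatters by 1 point, so J's charge does not show in f. The new flask has 1.00 of J per L, between the two runs, and its 8.0 min is later than the 3.00 min at which elm was flat. I therefore reckon G at 9.57 mM and L at 5.43 mM. One number is not enough, though: f holds G and L, no run read E, and so I commit to no value for E.

The forecast gives G 9.5 mM and L 5.4 mM, on the ground that “The plateau ignores J”, and it gives E 10 mM as a separate guess, which it calls very uncertain.

The flask gives G 9.58 mM, L 5.42 mM and E 5.20 mM, so the forecast's E stands too high by a factor of 1.92.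

    Q ⇌ E, rate k1*(csat - [E]) (kL = 0.240 s⁻¹)
    L + E ⇌ G (K = 340 M⁻¹, k = 5.00 M⁻¹ s⁻¹)
    J + E ⇌ X (K = 7800 M⁻¹, k = 9.90 M⁻¹ s⁻¹)

In this flask at 8.00 min, the relaxation half-life of L + E and G by that step alone, both ways together, is 0.170 min, far shorter than the time allowed, which is thermodynamic control, and G stands at 63.9 % of the L charged, beside the 63.8 % carried from the runs. A neighbour flask charged with 38 mM of L, so with 0.395 equiv of J, reckons by f to G 24.2 mM and L 13.8 mM, and it stands at G 24.3 mM and L 13.7 mM.

All runs stem from a simulated flask from invented constants, and the scatter is random.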